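The complex is conserved. With A the starting complex, B the complex with one exchanged, C the complex with two exchanged and E the over-reaction product, A + B + C + E stays at the amount of complex put in.

| setting | gamma | alpha | maple | elm | birch |
|---|---|---|---|---|---|
| starting complex | 0.050 M | 0.050 M | 0.050 M | 0.050 M | 0.050 M |
| incoming ligand | 0.57 equiv | 1.7 equiv | 4.00 equiv | 0.800 equiv | 1.20 equiv |
| remark | run made earlier | run made earlier |  |  |  |
| time |  |  | 6.0 min | 6.0 min | 6.0 min |

| run | time / min | complex with one exchanged / % | complex with two exchanged / % |
|---|---|---|---|
| gamma | 0.833 | 10.9 | 7.2 |
| gamma | 1.50 | 9.4 | 11.7 |
| gamma | 2.50 | 8.5 | 13.3 |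
| gamma | 3.00 | 9.6 | 12.2 |
| gamma | 4.00 | 11.4 | 14.1 |
| alpha | 0.333 | 10.4 | 16.8 |
| alpha | 0.667 | 10.3 | 25.6 |
| alpha | 1.33 | 6.8 | 35.1 |
| alpha | 2.00 | 7.5 | 35.3 |
| alpha | 4.00 | 7.1 | 40.2 |

(readings scatter by 1 percentage point)

- what was read earlier has a scatter of 1 percentage point, one standard deviation
- steps under discussion: starting complex + incoming ligand -> leaving ligand + complex with one exchanged; complex with two exchanged + incoming ligand -> over-reaction product; incoming ligand -> decomposed reagent; complex with one exchanged + incoming ligand -> leaving ligand + complex with two exchanged

* which of these holds the largest part of the starting complex at the end of maple (complex with one exchanged / complex with two exchanged / starting complex)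
* which of these holds the largest part of the starting complex at the end of elm (complex with one exchanged / complex with two exchanged / starting complex)
* which of these holds the largest part of the starting complex at the end of birch (complex with one exchanged / complex with two exchanged / starting complex)
* how much complex with one exchanged is there at the end of birch, in percent of the starting complex charged

A bench rule of thumb, at 0.050 M of starting complex: a fixed share y of the charged incoming ligand is taken to end on the complex, and the rest to decay. Below, "charge" means the equivalents of incoming ligand; B carries one incoming ligand, C 2 and E 3. Taking E as negligible in gamma, the readings from 1.50 min on give y = (B + 2C)/charge = 0.621.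

In alpha, from 1.33 min on, B stays flat within the scatter while C stands higher than B. B is read as a steady-state intermediate, spent about as fast as it is made while incoming ligand lasts. With each exchange taken as first order in its complex and in the same ligand, the ligand cancels from that balance and B/A comes out constant. The budget B + 2C + 3E = y × charge then puts E in alpha at 8.21%, and the balance puts A at 47.8%. This gives s = 0.149, the resting ratio B/A, a reading with the runs' scatter.

With E neglected, A = (2 − y × charge)/(2 + s), B = sA, and C is the remainder. The ratio y × charge/2 is the budget over the two exchanges each complex offers, and the border is where it reaches one, since the formula's A is zero there.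

| Flask | Ratio | A | B | C |
|---|---|---|---|---|
| elm | 0.248 | 70.0% | 10.4% | 19.6% |
| birch | 0.372 | 58.4% | 8.72% | 32.9% |
| maple | 1.24 | – | – | – |

Maple lies past the border, so this reckoning stops there. The judgement for maple is that C leads the three.

The forecast names complex with two exchanged for maple, starting complex for elm and starting complex for birch, and puts B in birch at 9%, slightly above this reckoning, on the ground that “All ligand is gone by 6 min”.

The flasks give complex with two exchanged, starting complex and starting complex, with 8.97% of B in birch.

    starting complex + incoming ligand → leaving ligand + complex with one exchanged (k = 0.220 /M/s)
    complex with two exchanged + incoming ligand → over-reaction product (k = 0.149 /M/s)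
    incoming ligand → decomposed reagent (k = 0.00526 /s)
    complex with one exchanged + incoming ligand → leaving ligand + complex with two exchanged (k = 1.50 /M/s)

The neighbour is birch charged with 3.00 equiv of incoming ligand. Its ratio is 0.931, below the border, and the formula gives A = 6.43%. The neighbour holds 15.3% of A, with 41.2% in E, which the formula neglected. The resting ratio, applied to that A, gives B = 2.28%, and the neighbour holds 2.62%.

The earlier runs and the new flask stem from a simulated flask with constants of no real substance, noise included.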